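**Strategy.** The target is cut at its lactone C–O bond and at C3–C4, which leaves an arene carrying a benzoate carbon (C1) on C8a and a benzylic carbon (C4) on the neighbouring C4a. C1, C4, Ca, Cb and C3' together are the carbon chain of trimethyl trans-aconitate with the benzene ring wedged between C1 and C4. The route therefore rests on inserting 3,5-bis(benzyloxy)benzyne into the CH2–CO2Me bond of the aconitate, which forms C4a–C4 and C8a–C1 in one operation and keeps the aconitate alkene. The aryne comes from an ortho-silyl aryl triflate; the isochromanone ring and both stereocentres are added afterwards with methyl glyoxylate.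

Key step: step 4

Remark on the target: it is read as (3S,4R), with the C3 ester and the C4 side chain trans, hydroxyls at C5, C6 and C8 (C7–H), and an E alkene whose free carboxyl is cis to C4. Because the ring holding the two stereocentres changes in step 7, the δ-lactone 18 must be cis, (2S,3R).

Remark on the precursor: benzyl ethers are kept on O6 and O8, since an ether oxygen at C8 steers the aryne addition and BCl3 removes benzyl without reducing the alkene. All three aconitate esters are methyl so that both ends of its anion are identical. C5 stays C–H so that only one oxygen flanks the triple bond.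

Assumption: 13 is obtained and used as the tautomer drawn (alkene conjugated with both esters), and methyl glyoxylate 16 is used as freshly distilled monomer.

**Step 1**
Reactants: 1 3,5-bis(benzyloxy)phenol
Product: 2 3,5-bis(benzyloxy)phenyl N-isopropylcarbamate
Conditions: i-PrNCO (1.5 equiv), Et3N (0.2 equiv), CH2Cl2, 23 °C
Reagents that add atoms: isopropyl isocyanate, CC(C)N=C=O
Why: Amine-catalysed addition of the phenol to the isocyanate (carbamoylation) gives the N–H carbamate, chosen because it is the strongest ortho-director on the ring and can later be removed by mild base.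

**Step 2**
Reactants: 2 3,5-bis(benzyloxy)phenyl N-isopropylcarbamate
Product: 6 3,5-bis(benzyloxy)-2-(trimethylsilyl)phenyl N-isopropylcarbamate, via N-silyl carbamate 3 (not isolated), via aryllithium 4 (not isolated), via bis-silyl carbamate 5 (not isolated)
Conditions: TBSOTf (1.1 equiv), TMEDA (1.1 equiv), Et2O, 0 → 23 °C; then n-BuLi (2.1 equiv), TMEDA (2.0 equiv), −78 °C; then TMSCl (3 equiv), −78 → 23 °C; aq. NaHSO4
Reagents that add atoms: chlorotrimethylsilane, C[Si](C)(C)Cl
Why: Directed ortho-metalation: after transient N-silylation, the carbamate and the neighbouring benzyloxy group jointly direct lithiation to C2 (C6 is equivalent by symmetry, and C4 between the two ethers lacks the stronger director), TMSCl silylates aryllithium 4, and the N-silyl group falls off on acidic work-up.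

**Step 3**
Reactants: 6 3,5-bis(benzyloxy)-2-(trimethylsilyl)phenyl N-isopropylcarbamate
Product: 8 3,5-bis(benzyloxy)-2-(trimethylsilyl)phenyl trifluoromethanesulfonate, via silyl phenol 7 (not isolated)
Conditions: Et2NH (1.25 equiv), DBU (1.5 equiv), MeCN, 40 °C; then PhNTf2 (1.5 equiv), 23 °C
Reagents that add atoms: N-phenylbis(trifluoromethanesulfonimide), O=S(=O)(N(c1ccccc1)S(=O)(=O)C(F)(F)F)C(F)(F)F
Why: One-pot carbamate cleavage and triflation: DBU triggers E1cB loss of isopropyl isocyanate (trapped by Et2NH as a urea) to give the phenoxide of 7, which PhNTf2 sulfonylates, leaving silicon and triflate on neighbouring carbons as needed for fluoride-induced 1,2-elimination.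

**Step 4**
Reactants: 8 3,5-bis(benzyloxy)-2-(trimethylsilyl)phenyl trifluoromethanesulfonate; 9 trimethyl trans-aconitate
Product: 13 methyl 2,4-bis(benzyloxy)-6-[(E)-2,3-bis(methoxycarbonyl)allyl]benzoate, via aryne 10 (not isolated), via aryl anion 11 (not isolated), via benzocyclobutenoxide 12 (not isolated)
Conditions: 9 (1.5 equiv), KF (3 equiv), 18-crown-6 (3 equiv), THF, 0 → 23 °C, 8 added over 2 h
Reagents that add atoms: none
Why: Proposed new method: fluoride unmasks aryne 10 from 8 and deprotonates 9 to its symmetrical tris(ester) allyl anion, which adds through a terminal carbon to the aryne carbon remote from the flanking benzyloxy group (the future C4a), so that aryl anion 11 sits at the future C8a between that benzyloxy group and the new substituent. Anion 11 attacks the ester on the carbon just arylated (4-exo-trig) to give benzocyclobutenoxide 12, which opens by C–C cleavage to the methyl benzoate and a benzylic, vinylogous ester carbanion; protonation by 9 or on work-up is expected to return the alkene to conjugation with both esters, and no ring and no stereocentre remain in 13. The closest known reaction type is the fluoride-mediated acyl-alkylation of arynes, that is, insertion into the C–C sigma bond of beta-keto esters and malonates; new here is a pronucleophile whose carbanion is an extended allyl system and whose migrating acyl group is a plain ester with a second ester one carbon further away. Regioselectivity of the aryne addition is secured by the inductively withdrawing benzyloxy group beside the triple bond, which distorts the aryne so that attack at the remote carbon is favoured, and because the anion of 9 has equivalent ends only one carbon adduct can form. The step also needs 4-exo attack on the adjacent ester to win over 5-exo attack on the central ester and over protonation of 11; the adjacent ester is held closest to the aryl anion, and the leaving carbanion is much better stabilised than in the malonate case, which should favour closure and fragmentation.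

**Step 5**
Reactants: 13 methyl 2,4-bis(benzyloxy)-6-[(E)-2,3-bis(methoxycarbonyl)allyl]benzoate
Product: 15 methyl 2,4-bis(benzyloxy)-6-[(1Z)-4-{[tert-butyl(dimethyl)silyl]oxy}-4-methoxy-2-(methoxycarbonyl)buta-1,3-dien-1-yl]benzoate, via lithium dienolate 14 (not isolated)
Conditions: LiN(SiMe3)2 (1.05 equiv), THF, −78 °C, 15 min; TBSOTf (1.1 equiv), −78 → 0 °C; hexane, filtration under argon, used crude
Reagents that add atoms: tert-butyldimethylsilyl trifluoromethanesulfonate, CC(C)(C)[Si](C)(C)OS(=O)(=O)C(F)(F)F
Why: Silyl dienolate formation: kinetic deprotonation of the only acidic site, the benzylic CH2 that is gamma to the C3' ester, gives the vinylogous enolate 14, which the hard silyl triflate traps on the C3' ester oxygen; allylic 1,3-strain with the C3' ester cis to C4 keeps the aryl group turned away from Cb during deprotonation, so the new C4=Ca bond should be Z and the aryl group outward in the s-cis diene.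

**Step 6**
Reactants: 15 methyl 2,4-bis(benzyloxy)-6-[(1Z)-4-{[tert-butyl(dimethyl)silyl]oxy}-4-methoxy-2-(methoxycarbonyl)buta-1,3-dien-1-yl]benzoate; 16 methyl glyoxylate
Product: 18 dimethyl (2S,3R)-3-[3,5-bis(benzyloxy)-2-(methoxycarbonyl)phenyl]-6-oxo-3,6-dihydro-2H-pyran-2,4-dicarboxylate, via ortho ester cycloadduct 17 (not isolated)
Conditions: Cu(OTf)2 (10 mol %), (S,S)-t-Bu-box [2,2'-(propane-2,2-diyl)bis((4S)-4-tert-butyl-4,5-dihydro-1,3-oxazole)] (11 mol %), 16 (2 equiv), 4 Å MS, CH2Cl2, −78 → −40 °C; then TFA (0.2 equiv), CH2Cl2, 0 °C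
Reagents that add atoms: none
Why: Catalytic enantioselective hetero-Diels–Alder reaction (a stepwise Mukaiyama aldol–ring closure leads to the same adduct) of the 1-alkoxy-1-silyloxy diene with glyoxylate held as a five-membered chelate on divalent copper: by the square-planar chelate model the tert-butyl groups of the (S,S)-ligand leave the Si face of the aldehyde open and set pyran C2 (later C3) as S, endo placement of the chelated ester under the diene whose aryl group points outward sets pyran C3 (later C4) as R and cis to C2, and acid then collapses ortho ester 17 to the δ-lactone, which exists only with C3' cis to C4 and so fixes the E geometry of the final alkene.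

**Step 7**
Reactants: 18 dimethyl (2S,3R)-3-[3,5-bis(benzyloxy)-2-(methoxycarbonyl)phenyl]-6-oxo-3,6-dihydro-2H-pyran-2,4-dicarboxylate
Product: 20 (E)-3-[(3S,4R)-6,8-bis(benzyloxy)-3-(methoxycarbonyl)-1-oxoisochroman-4-yl]-4-methoxy-4-oxobut-2-enoic acid, via hydroxy carboxylate 19 (not isolated)
Conditions: LiOH·H2O (1.05 equiv), THF/H2O (4:1), 0 → 23 °C; then aq. NaHSO4 to pH 3, 0 °C
Reagents that add atoms: lithium hydroxide, [Li+].[OH-]
Why: Translactonization: hydroxide opens the δ-lactone, which as a cyclic ester is saponified much faster than the methyl esters, and the freed C3 hydroxyl of 19 then closes 6-exo-trig on the ortho methyl benzoate (the lactonization typical of 2-(2-hydroxyalkyl)benzoates) while the C3' carboxylate can neither re-close nor readily be deprotonated at C4, so C3' emerges as the only free acid and both stereocentres are carried over unchanged (cis in 18 and trans in 20 describe the same configuration in different rings).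

**Step 8**
Reactants: 20 (E)-3-[(3S,4R)-6,8-bis(benzyloxy)-3-(methoxycarbonyl)-1-oxoisochroman-4-yl]-4-methoxy-4-oxobut-2-enoic acid
Product: 21 (E)-3-[(3S,4R)-6,8-dihydroxy-3-(methoxycarbonyl)-1-oxoisochroman-4-yl]-4-methoxy-4-oxobut-2-enoic acid
Conditions: BCl3 (6 equiv), C6HMe5 (6 equiv), CH2Cl2, −78 °C; then H2O/THF, −78 → 0 °C
Reagents that add atoms: none
Why: Lewis-acid debenzylation with a cation scavenger: BCl3 cleaves both aryl benzyl ethers at −78 °C (the C8 ether first, through chelation with the lactone carbonyl) and pentamethylbenzene captures the benzyl cations, conditions that leave methyl esters, lactone, acid and the electron-poor alkene alone, whereas hydrogenolysis would reduce the alkene.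

**Step 9**
Reactants: 21 (E)-3-[(3S,4R)-6,8-dihydroxy-3-(methoxycarbonyl)-1-oxoisochroman-4-yl]-4-methoxy-4-oxobut-2-enoic acid
Product: 23 (E)-4-methoxy-3-[(3S,4R)-5,6,8-trihydroxy-3-(methoxycarbonyl)-1-oxoisochroman-4-yl]-4-oxobut-2-enoic acid (CNP0546035.1), via hydroxyquinone 22 (not isolated)
Conditions: (KSO3)2NO (2.5 equiv), KH2PO4 buffer (pH 6), H2O/acetone, 0 °C; then Na2S2O4 (aq., excess), EtOAc, argon; work-up at pH 3
Reagents that add atoms: potassium nitrosodisulfonate, [K+].[K+].[O]N(S(=O)(=O)[O-])S(=O)(=O)[O-]
Why: Teuber oxidation followed by reduction: the nitrosodisulfonate radical oxidises the resorcinol at C5, the only ring position para to a hydroxyl (C8–OH) and ortho to the other (C6–OH), to the 6-hydroxy-5,8-quinone 22, which dithionite reduces immediately to the 5,6,8-triol at near-neutral pH where neither stereocentre should be labile.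

**Compound list**

1 | 3,5-bis(benzyloxy)phenol | Oc1cc(OCc2ccccc2)cc(OCc2ccccc2)c1 | starting material
2 | 3,5-bis(benzyloxy)phenyl N-isopropylcarbamate | CC(C)NC(=O)Oc1cc(OCc2ccccc2)cc(OCc2ccccc2)c1 | intermediate
3 | 3,5-bis(benzyloxy)phenyl N-[tert-butyl(dimethyl)silyl]-N-isopropylcarbamate (in situ) | CC(C)N(C(=O)Oc1cc(OCc2ccccc2)cc(OCc2ccccc2)c1)[Si](C)(C)C(C)(C)C | intermediate
4 | 2-lithio derivative of 3 (in situ) | CC(C)N(C(=O)Oc1cc(OCc2ccccc2)cc(OCc2ccccc2)c1[Li])[Si](C)(C)C(C)(C)C | intermediate
5 | 3,5-bis(benzyloxy)-2-(trimethylsilyl)phenyl N-[tert-butyl(dimethyl)silyl]-N-isopropylcarbamate (in situ) | CC(C)N(C(=O)Oc1cc(OCc2ccccc2)cc(OCc2ccccc2)c1[Si](C)(C)C)[Si](C)(C)C(C)(C)C | intermediate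
6 | 3,5-bis(benzyloxy)-2-(trimethylsilyl)phenyl N-isopropylcarbamate | CC(C)NC(=O)Oc1cc(OCc2ccccc2)cc(OCc2ccccc2)c1[Si](C)(C)C | intermediate
7 | 3,5-bis(benzyloxy)-2-(trimethylsilyl)phenol (in situ, as its amidinium phenoxide) | Oc1cc(OCc2ccccc2)cc(OCc2ccccc2)c1[Si](C)(C)C | intermediate
8 | 3,5-bis(benzyloxy)-2-(trimethylsilyl)phenyl trifluoromethanesulfonate | C[Si](C)(C)c1c(OCc2ccccc2)cc(OCc2ccccc2)cc1OS(=O)(=O)C(F)(F)F | intermediate
9 | trimethyl trans-aconitate (trimethyl (E)-prop-1-ene-1,2,3-tricarboxylate) | COC(=O)C/C(C(=O)OC)=C\C(=O)OC | starting material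
10 | 3,5-bis(benzyloxy)benzyne (in situ) | C1#CC(OCc2ccccc2)=CC(OCc2ccccc2)=C1 | intermediate
11 | potassium 2,4-bis(benzyloxy)-6-[(2E)-1,2,3-tris(methoxycarbonyl)prop-2-en-1-yl]phenide (in situ, CH centre racemic) | COC(=O)C(/C(C(=O)OC)=C\C(=O)OC)c1cc(OCc2ccccc2)cc(OCc2ccccc2)[c-]1.[K+] | intermediate
12 | potassium 3,5-bis(benzyloxy)-8-[(E)-1,2-bis(methoxycarbonyl)vinyl]-7-methoxybicyclo[4.2.0]octa-1,3,5-trien-7-olate (in situ, racemic) | COC1([O-])C(/C(C(=O)OC)=C\C(=O)OC)c2cc(OCc3ccccc3)cc(OCc3ccccc3)c21.[K+] | intermediate
13 | methyl 2,4-bis(benzyloxy)-6-[(E)-2,3-bis(methoxycarbonyl)allyl]benzoate | COC(=O)c1c(OCc2ccccc2)cc(OCc2ccccc2)cc1C/C(C(=O)OC)=C\C(=O)OC | intermediate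
14 | lithium dienolate of 13, O-lithiated at C3', Z at C4=Ca (in situ; enolate geometry not defined) | COC(=O)/C(C=C(OC)[O-])=C\c1cc(OCc2ccccc2)cc(OCc2ccccc2)c1C(=O)OC.[Li+] | intermediate
15 | methyl 2,4-bis(benzyloxy)-6-[(1Z)-4-{[tert-butyl(dimethyl)silyl]oxy}-4-methoxy-2-(methoxycarbonyl)buta-1,3-dien-1-yl]benzoate (ketene acetal geometry not defined) | COC(=O)/C(C=C(OC)O[Si](C)(C)C(C)(C)C)=C\c1cc(OCc2ccccc2)cc(OCc2ccccc2)c1C(=O)OC | intermediate
16 | methyl glyoxylate | COC(=O)C=O | starting material
17 | dimethyl (2S,3R)-3-[3,5-bis(benzyloxy)-2-(methoxycarbonyl)phenyl]-6-{[tert-butyl(dimethyl)silyl]oxy}-6-methoxy-3,6-dihydro-2H-pyran-2,4-dicarboxylate (in situ, both C6 epimers) | COC(=O)C1=CC(OC)(O[Si](C)(C)C(C)(C)C)O[C@H](C(=O)OC)[C@@H]1c2cc(OCc3ccccc3)cc(OCc3ccccc3)c2C(=O)OC | intermediate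
18 | dimethyl (2S,3R)-3-[3,5-bis(benzyloxy)-2-(methoxycarbonyl)phenyl]-6-oxo-3,6-dihydro-2H-pyran-2,4-dicarboxylate (cis) | COC(=O)C1=CC(=O)O[C@H](C(=O)OC)[C@@H]1c2cc(OCc3ccccc3)cc(OCc3ccccc3)c2C(=O)OC | intermediate
19 | lithium (E)-3-{(1R,2S)-1-[3,5-bis(benzyloxy)-2-(methoxycarbonyl)phenyl]-2-hydroxy-3-methoxy-3-oxopropyl}-4-methoxy-4-oxobut-2-enoate (in situ) | COC(=O)/C(=C/C(=O)[O-])[C@H]([C@H](O)C(=O)OC)c1cc(OCc2ccccc2)cc(OCc2ccccc2)c1C(=O)OC.[Li+] | intermediate
20 | (E)-3-[(3S,4R)-6,8-bis(benzyloxy)-3-(methoxycarbonyl)-1-oxoisochroman-4-yl]-4-methoxy-4-oxobut-2-enoic acid | COC(=O)/C(=C/C(=O)O)[C@H]1c2cc(OCc3ccccc3)cc(OCc3ccccc3)c2C(=O)O[C@@H]1C(=O)OC | intermediate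
21 | (E)-3-[(3S,4R)-6,8-dihydroxy-3-(methoxycarbonyl)-1-oxoisochroman-4-yl]-4-methoxy-4-oxobut-2-enoic acid | COC(=O)/C(=C/C(=O)O)[C@H]1c2cc(O)cc(O)c2C(=O)O[C@@H]1C(=O)OC | intermediate
22 | (E)-3-[(3S,4R)-6-hydroxy-3-(methoxycarbonyl)-1,5,8-trioxo-3,4,5,8-tetrahydro-1H-isochromen-4-yl]-4-methoxy-4-oxobut-2-enoic acid (in situ) | COC(=O)/C(=C/C(=O)O)[C@H]1C2=C(C(=O)O[C@@H]1C(=O)OC)C(=O)C=C(O)C2=O | intermediate
23 | (E)-4-methoxy-3-[(3S,4R)-5,6,8-trihydroxy-3-(methoxycarbonyl)-1-oxoisochroman-4-yl]-4-oxobut-2-enoic acid | COC(=O)/C(=C/C(=O)O)[C@H]1c2c(O)c(O)cc(O)c2C(=O)O[C@@H]1C(=O)OC | target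

**Totals**

Total step count: 9. Longest linear sequence: 9 steps (1 → 23); 9 and 16 are purchased and enter at steps 4 and 6.

**Steps most likely to fail**

1. Step 4 (new method).
 - What may go wrong: before the four-membered ring closes, aryl anion 11 may attack the central ester through a five-membered transition state (leading on to an indenone). It may also be quenched by proton transfer from the acidic pronucleophile, which gives plain arylation without acyl shift. Compound 9 may self-condense by conjugate addition of its own anion, and the alkene of 13 may migrate into conjugation with the arene.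
 - Fallback (known reactions only): it sets out from carbamate 2 through aryllithium 4 and from methyl glyoxylate 16, and rejoins the route at 13. Aryllithium 4, generated as in step 2, is quenched with methyl chloroformate instead of TMSCl to give the N-silylated ester carbamate F1 and, after acidic work-up, 3,5-bis(benzyloxy)-2-(methoxycarbonyl)phenyl N-isopropylcarbamate F2. The step 3 protocol (Et2NH, DBU, then PhNTf2) converts F2 through methyl 2,4-bis(benzyloxy)-6-hydroxybenzoate F3 into the aryl triflate methyl 2,4-bis(benzyloxy)-6-{[(trifluoromethyl)sulfonyl]oxy}benzoate F4. Miyaura borylation (B2pin2, PdCl2(dppf), KOAc, dioxane, 80 °C) gives methyl 2,4-bis(benzyloxy)-6-(4,4,5,5-tetramethyl-1,3,2-dioxaborolan-2-yl)benzoate F5. In parallel, a Morita–Baylis–Hillman reaction of 16 with methyl acrylate (DABCO) gives dimethyl 2-hydroxy-3-methylidenebutanedioate F6. Rhodium-catalysed addition of F5 to F6 with β-hydroxy elimination ([Rh(OH)(cod)]2, MeOH, 50 °C) joins the aryl carbon to the methylene carbon and should deliver the E 2-benzylfumarate 13 directly, without passing through the delocalised carbanion.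

2. Step 6.
 - What may go wrong: poor facial discrimination at the aldehyde, exo approach (giving the trans-lactone), or attack at Cb instead of C4. A stepwise aldol through the s-trans diene is also possible; its open-chain product has C3' trans to C4 and cannot lactonise. A diene that has lost its Z geometry (aryl inward) would favour that last pathway. Should the sense of induction prove opposite to the model, the (R,R)-ligand is used.
 - Fallback: it sets out from 15 and 16 and rejoins at 18. The cycloaddition is run without a chiral ligand under Eu(fod)3 catalysis (fod = 6,6,7,7,8,8,8-heptafluoro-2,2-dimethyloctane-3,5-dionate; CH2Cl2, 23 °C), conditions that favour the concerted endo pathway. This gives, through the racemic ortho ester cycloadduct F7 and TFA treatment, the racemic cis-lactone F8. F8 is resolved by preparative chromatography on a chiral stationary phase (amylose tris(3,5-dimethylphenylcarbamate)), and the (2S,3R) enantiomer 18 is carried on.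

3. Step 7.
 - What may go wrong: the freed hydroxyl may close on the Ca ester (five-membered lactone) instead of the hindered benzoate, hydroxide may also cleave the activated C3 methyl ester, or base may epimerise C4 before the lactone opens.
 - Fallback: it sets out from 18 and rejoins at 21, bypassing 19 and 20. The benzyl ethers are removed first under the step 8 conditions to give the diphenol lactone dimethyl (2S,3R)-3-[3,5-dihydroxy-2-(methoxycarbonyl)phenyl]-6-oxo-3,6-dihydro-2H-pyran-2,4-dicarboxylate F9. F9 is then equilibrated under acid with a little water (TsOH·H2O, 0.2 equiv, 1,2-dichloroethane, 60 °C, methanol allowed to distil out). Reversible hydrolysis of the δ-lactone and acid-catalysed transesterification onto the hydrogen-bond-activated salicylate ester should drain the system, with loss of methanol, to the chelated 8-hydroxyisochromanone 21. This runs under thermodynamic control, with no base present to threaten C3 or C4.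

**Further compounds**

F1 | step 4 | 3,5-bis(benzyloxy)-2-(methoxycarbonyl)phenyl N-[tert-butyl(dimethyl)silyl]-N-isopropylcarbamate (in situ) | COC(=O)c1c(OCc2ccccc2)cc(OCc2ccccc2)cc1OC(=O)N(C(C)C)[Si](C)(C)C(C)(C)C
F2 | step 4 | 3,5-bis(benzyloxy)-2-(methoxycarbonyl)phenyl N-isopropylcarbamate | COC(=O)c1c(OCc2ccccc2)cc(OCc2ccccc2)cc1OC(=O)NC(C)C
F3 | step 4 | methyl 2,4-bis(benzyloxy)-6-hydroxybenzoate (in situ) | COC(=O)c1c(O)cc(OCc2ccccc2)cc1OCc1ccccc1
F4 | step 4 | methyl 2,4-bis(benzyloxy)-6-{[(trifluoromethyl)sulfonyl]oxy}benzoate | COC(=O)c1c(OCc2ccccc2)cc(OCc2ccccc2)cc1OS(=O)(=O)C(F)(F)F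
F5 | step 4 | methyl 2,4-bis(benzyloxy)-6-(4,4,5,5-tetramethyl-1,3,2-dioxaborolan-2-yl)benzoate | COC(=O)c1c(OCc2ccccc2)cc(OCc2ccccc2)cc1B1OC(C)(C)C(C)(C)O1
F6 | step 4 | dimethyl 2-hydroxy-3-methylidenebutanedioate (racemic) | COC(=O)C(=C)C(O)C(=O)OC
F7 | step 6 | racemic cis ortho ester cycloadduct (17 plus its enantiomer, C6 epimers) | COC(=O)C1=CC(OC)(O[Si](C)(C)C(C)(C)C)O[C@H](C(=O)OC)[C@@H]1c2cc(OCc3ccccc3)cc(OCc3ccccc3)c2C(=O)OC.COC(=O)C1=CC(OC)(O[Si](C)(C)C(C)(C)C)O[C@@H](C(=O)OC)[C@H]1c2cc(OCc3ccccc3)cc(OCc3ccccc3)c2C(=O)OC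
F8 | step 6 | racemic cis-lactone (18 plus its (2R,3S) enantiomer) | COC(=O)C1=CC(=O)O[C@H](C(=O)OC)[C@@H]1c2cc(OCc3ccccc3)cc(OCc3ccccc3)c2C(=O)OC.COC(=O)C1=CC(=O)O[C@@H](C(=O)OC)[C@H]1c2cc(OCc3ccccc3)cc(OCc3ccccc3)c2C(=O)OC
F9 | step 7 | dimethyl (2S,3R)-3-[3,5-dihydroxy-2-(methoxycarbonyl)phenyl]-6-oxo-3,6-dihydro-2H-pyran-2,4-dicarboxylate | COC(=O)C1=CC(=O)O[C@H](C(=O)OC)[C@@H]1c2cc(O)cc(O)c2C(=O)OC
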